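Lignan numbering is used throughout. C7, C8 and C9 belong to the half whose benzylic carbon lies in the ring, and C7', C8' and C9' to the other half. Ring A is O1–C7–C8–C8'–C9'. In oxolane numbering C7 = C2, C8 = C3, C8' = C4 and C9' = C5.

## The problem

The target (11) consists of two guaiacylpropane halves joined by the C8–C8' bond and by one ether oxygen, which closes the tetrahydrofuran ring A (O1, C7, C8, C8', C9'). Ring A carries a guaiacyl group at C7, the hydroxymethyl carbon C9 at C8, and the guaiacyl carbinol C7' at C8'. The four stereocentres are contiguous (7S,8R,8'R,7'S). C7 and C8 are trans. C8 and C8' are cis, which is the less stable arrangement and is lost whenever C8 or C8' sits next to a carbonyl group. C7' lies outside the ring and can be controlled only through C8'. C7 can direct C8 and C8 can direct C8', so one absolute stereocentre at C7 suffices if C7' can be coupled rigidly to C8'. Both benzylic C–O bonds (C7–O1 and C7'–OH) are para to a phenol oxygen. Acid or heat ionises them through quinone methides, which epimerises C7 and C7' and lets O9 close onto C7' to give the furofuran. The same bonds are open to hydrogenolysis.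

The enabling feature is that O1 ties C7 to C9'. C8 and C8' are therefore the ends of the three-atom tether C7–O1–C9', and each bears one exocyclic oxygenated carbon (C9 and C7'). The 1,4-diol C9–C8–C8'–C7' on ring A is thus the imprint of a hydrometallative cyclisation of a 1,6-enyne, with C8=C9 as the alkene and C8'≡C7' as the alkyne.

## Retrosynthesis

**11 ⇒ 10.**
- Only the two phenolic O–H bonds are changed, to O–benzyl.
- The phenols stay masked to the end because the free p-hydroxybenzyl systems ionise.
- Benzyl is chosen because both aryl building blocks are sold as benzyl ethers.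
- The forward step must cleave two aryl benzyl ethers and leave C7'–OH and C7–O1 intact.

**10 ⇒ 8 (through 9).**
- The bonds cut are C7'–O, C8'–H and C9–O. Both hydroxyl groups are traced to C–B bonds, and the pair C8'/C7' to one suprafacial addition of H–B to an exocyclic Z double bond C8'=C7'.
- The neighbouring cuts (C7'–aryl or C7'–C8', that is addition to a C8' aldehyde or an aldol) leave C7' to acyclic induction and pass through an epimerisable cis carbonyl compound.
- Here C8' and C7' arise in the same event. The face is chosen by the substituent on C8, and attack anti to it gives the cis relationship.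
- Compound 8 has two stereocentres and two hydroxyl groups fewer than 10.
- The forward reaction must place boron at C7' and approach anti to C9.

**8 ⇒ 7.**
- The bonds cut are C8–C8', C9–B and C7'–H.
- Closing ring A at O1–C7 or O1–C9' would require the whole acyclic stereotetrad first.
- Cutting the central C8–C8' bond with O1 already in place gives an acyclic enyne with one stereocentre, and the tether decides which carbons are joined.
- The forward reaction must add H–metal syn to the alkyne, which fixes the Z geometry. It must close the ring 5-exo, place C9 trans to the C7 aryl group, and hand C9 to boron.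

**7 ⇒ 3 + 6.**
- The bond cut is C7–O1.
- The alternative O1–C9' cut (Williamson) needs a preformed enantioenriched allylic alcohol.
- Cutting C7–O1 lets one catalytic asymmetric allylic etherification both join the two halves and create the only stereocentre that must be set absolutely.
- Compounds 3 and 6 are achiral and of equal size.

**3 ⇒ 1 + 2 and 6 ⇒ 4 + 5.**
- The C7=C8 bond of 3 comes from cross-metathesis. The aryl–C7' bond of 6 comes from Sonogashira coupling.
- Each is one step from purchased materials.

## Roads not taken

**Alternative 1:** This is the most obvious plan.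
- *Cut:* C7'–C8' and C7–C8 as two aldol bonds, and O1–C7 as a cationic ring closure.
- *Forward key steps:* An auxiliary-controlled syn aldol reaction sets C7'/C8' and leads, after several functional-group changes, to the β-substituted butyrolactone A1. Its enolate adds to the second aryl aldehyde trans to the side chain to give A2. Hydride reduction and acid then close ring A through the C7 cation.
- *Why the chosen plan is better:* Each stereocentre is bought separately with a stoichiometric auxiliary. O7' must be protected, since it otherwise competes for the C7 cation. C9 and C9' need redox corrections. The ring closure uses acid on exactly the bonds that ionise. The route would be about twice as long.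

**Alternative 2:** This plan uses the hidden C2 symmetry. Both halves are (7S,8R), and O7 is γ to C9' just as O7' is γ to C9.
- *Cut:* C8–C8', by dimerisation to the stereolabile diaroylsuccinate A3.
- *Forward key step:* A double dynamic kinetic resolution (asymmetric transfer hydrogenation, then lactonisation) sets all four centres and gives the C2-symmetric dilactone A4.
- *Why the chosen plan is better:* The target is not C2-symmetric. One lactone must end as the ether C7–O1–C9'H2 and the other as the diol. The two carbonyl groups are homotopic, so the first reduction is selective only statistically. Three separate reductions follow, and one is a Lewis-acid deoxygenation beside two electron-rich benzylic C–O bonds. In the key step the half-reduced hydroxy ketone can close onto the remaining ketone and dehydrate, and each ketone is flanked by a fully branched carbon.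

**Alternative 3:**
- *Cut:* C8–C9 and C8'–C7' together.
- *Forward key step:* A (2+2) cycloaddition of an aryl keteniminium salt to the C8=C8' bond of the dihydrofuran A5 (from an asymmetric Heck arylation), anti to the C7 aryl group. This gives cyclobutanone A6 with a temporary C9–C7' bond. Base puts the aryl group exo, Baeyer–Villiger oxidation inserts oxygen with retention, and hydride reduction leads to 10.
- *Why the chosen plan is better:* The stereochemistry is closed, but on the attacked face both neighbours of the double bond show only hydrogen. The regiochemistry therefore rests on small inductive differences. A strong electrophile also meets the doubly activated C7–O1 bond. In the chosen plan the tether fixes the regiochemistry.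

Key step: step 4

Assumption: in step 3 the antipode of the phosphoramidite ligand is the one that delivers the S ether 7; both antipodes are commercial.

## Route

Step 1
Reactants: 1 1-(benzyloxy)-4-ethenyl-2-methoxybenzene; 2 prop-2-en-1-yl acetate
Product: 3 (2E)-3-[4-(benzyloxy)-3-methoxyphenyl]prop-2-en-1-yl acetate
Conditions: second-generation Grubbs catalyst (3 mol%), 2 (3 equiv), CH2Cl2, 40 °C
Reagents that add atoms: none
Why: Olefin cross-metathesis of a styrene with an excess of an allylic acetate; loss of ethene drives the reaction, and the conjugated E alkene is the thermodynamic product.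

Step 2
Reactants: 4 1-(benzyloxy)-4-bromo-2-methoxybenzene; 5 prop-2-yn-1-ol
Product: 6 3-[4-(benzyloxy)-3-methoxyphenyl]prop-2-yn-1-ol
Conditions: PdCl2(MeCN)2 (2 mol%), XPhos (6 mol%), Cs2CO3, MeCN, 80 °C
Reagents that add atoms: none
Why: Copper-free Sonogashira coupling; the bulky electron-rich phosphine allows oxidative addition of the electron-rich aryl bromide, and the free hydroxyl group is tolerated.

Step 3
Reactants: 3 cinnamyl-type acetate; 6 arylpropargyl alcohol
Product: 7 1-(benzyloxy)-4-[(1S)-1-({3-[4-(benzyloxy)-3-methoxyphenyl]prop-2-yn-1-yl}oxy)prop-2-en-1-yl]-2-methoxybenzene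
Conditions: [Ir(cod)Cl]2 (2 mol%), BINOL-derived N,N-bis(1-phenylethyl)phosphoramidite (4 mol%, activated with n-PrNH2), K3PO4, toluene, rt
Reagents that add atoms: none
Why: Iridium-catalysed asymmetric allylic etherification with an aliphatic alcohol; the cyclometallated iridium–phosphoramidite complex ionises 3 and directs the oxygen of 6 to the aryl-bearing allyl terminus (branched ether). The catalyst sets C7 as S.

Step 4
Reactants: 7 enyne
Product: 8 2-({(2S,3S,4Z)-2-[4-(benzyloxy)-3-methoxyphenyl]-4-[4-(benzyloxy)-3-methoxybenzylidene]oxolan-3-yl}methyl)-4,4,5,5-tetramethyl-1,3,2-dioxaborolane (aryl at C7 and CH2B at C8 trans)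
Conditions: Pd(OAc)2 (5 mol%), B2pin2 (1.2 equiv), MeOH (1 equiv), toluene, 50 °C
Reagents that add atoms: bis(pinacolato)diboron, CC1(C)OB(OC1(C)C)B1OC(C)(C)C(C)(C)O1
Why: Pd(OAc)2, B2pin2 and MeOH generate a palladium hydride that adds syn across C8'≡C7' with palladium at C8', the only regioisomer that the coordinated vinyl group allows to cyclise; the alkenyl–Pd bond then inserts C8=C9, and the primary C9–Pd species is captured by B2pin2 (transmetallation, reductive elimination). The closest known reaction type is the palladium-catalysed borylative cyclisation of 1,6-enynes with internal alkynes, oxygen-tethered ones included. Ring A closes in the 5-exo-trig mode (C8'–C8 bond), and the three-atom tether C9'–O1–C7 disfavours the 6-endo path. C8 is the only new stereocentre: in the insertion the C7–H bond eclipses C8=C9 to minimise allylic 1,3-strain, O1 lies on the face from which C8' arrives and the aryl group on the other, so C9 ends trans to the C7 aryl group. The exocyclic alkene forms as the Z isomer only (H7' cis to C8, aryl cis to C9'), because hydropalladation is syn and insertion keeps the alkene geometry; this geometry stores the C8'/C7' relationship. The step needs the hydride to choose the alkyne over the vinyl group, which the stronger binding and faster insertion of alkynes secure, and it needs boron transfer to outrun β-hydride elimination. The allylic C7–O1 bond should stay intact because an alkoxide is a poor leaving group under these neutral conditions.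

Step 5
Reactants: 8 homoallylic boronate
Product: 10 {(2S,3R,4R)-2-[4-(benzyloxy)-3-methoxyphenyl]-4-{(S)-[4-(benzyloxy)-3-methoxyphenyl](hydroxy)methyl}oxolan-3-yl}methanol, via benzylic borane 9 (not isolated)
Conditions: BH3·SMe2, THF, 0 °C to rt; then aq. NaOH, 30% H2O2, 0 °C
Reagents that add atoms: borane–dimethyl sulfide, C[S+](C)[BH3-] (boron of 9); hydrogen peroxide, OO (both new oxygen atoms of 10)
Why: Hydroboration–oxidation; boron goes to the less substituted, benzylic C7' and hydrogen to C8' in one suprafacial event on the face anti to the CH2B group at C8. This puts the side chain cis to C9 (8'R) and, from the Z alkene, gives 7'S. Alkaline H2O2 replaces both C–B bonds by C–O with retention.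

Step 6
Reactants: 10 di-O-benzyl derivative of the target
Product: 11 target, (7S,8R,7'S,8'R)
Conditions: H2 (1 atm), 10% Pd/C, EtOAc, rt, stopped after uptake of 2 equiv
Reagents that add atoms: none
Why: Hydrogenolysis of aryl benzyl ethers is faster than that of a secondary benzylic alcohol or a cyclic benzylic ether in a neutral aprotic solvent; no stereocentre is touched.

## Compound list

1 | 1-(benzyloxy)-4-ethenyl-2-methoxybenzene | C=Cc1ccc(OCc2ccccc2)c(OC)c1 | starting material
2 | prop-2-en-1-yl acetate | C=CCOC(C)=O | starting material
3 | (2E)-3-[4-(benzyloxy)-3-methoxyphenyl]prop-2-en-1-yl acetate | COc1cc(/C=C/COC(C)=O)ccc1OCc1ccccc1 | intermediate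
4 | 1-(benzyloxy)-4-bromo-2-methoxybenzene | COc1cc(Br)ccc1OCc1ccccc1 | starting material
5 | prop-2-yn-1-ol | C#CCO | starting material
6 | 3-[4-(benzyloxy)-3-methoxyphenyl]prop-2-yn-1-ol | COc1cc(C#CCO)ccc1OCc1ccccc1 | intermediate
7 | (S)-1-arylallyl 3-arylpropargyl ether (1,6-enyne) | COc1cc(C#CCO[C@H](c2ccc(OCc3ccccc3)c(OC)c2)C=C)ccc1OCc1ccccc1 | intermediate
8 | (2S,3S,4Z)-2-aryl-4-benzylidene-3-(pinacolatoborylmethyl)oxolane | COc1cc(/C=C2\CO[C@H](c3ccc(OCc4ccccc4)c(OC)c3)[C@H]2CB5OC(C)(C)C(C)(C)O5)ccc1OCc1ccccc1 | intermediate
9 | benzylic borane (BH2 at C7' with the configuration of the OH of 10, Bpin at C9) | COc1cc([C@@H](B)[C@H]2CO[C@H](c3ccc(OCc4ccccc4)c(OC)c3)[C@H]2CB5OC(C)(C)C(C)(C)O5)ccc1OCc1ccccc1 | intermediate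
10 | di-O-benzyl derivative of the target | COc1cc([C@@H](O)[C@H]2CO[C@H](c3ccc(OCc4ccccc4)c(OC)c3)[C@H]2CO)ccc1OCc1ccccc1 | intermediate
11 | target | COc1cc([C@@H](O)[C@H]2CO[C@H](c3ccc(O)c(OC)c3)[C@H]2CO)ccc1O | target

Total step count: 6. Longest linear sequence: 5 steps (steps 1, 3, 4, 5, 6).

## Least certain steps

**Step 4 (key step).** The most likely failure is β-hydride elimination from the C9–Pd intermediate before boron is transferred. The other is hydride-induced migration of the vinyl double bond into conjugation with the aryl group. Both can occur because the C8–H and C7–H bonds are within reach of the metal. The fallback replaces hydropalladation by oxidative cyclometallation at an early metal. From 7, divalent titanium, (η2-propene)Ti(OiPr)2 made from Ti(OiPr)4 and 2 iPrMgCl (Et2O, −50 to −20 °C), should bind the alkyne and insert the vinyl group to give the titanabicycle F1. In F1 one metal holds C9 and C7', which gives the same alkene geometry and leaves no open site for β-hydride elimination. Dry O2 oxidises the more reactive C(sp3)–Ti bond, and aqueous work-up protonates the alkenyl–Ti bond with retention, giving the homoallylic alcohol F2. F2 goes on through the silyl ether F3 and the alcohol F4, as described under step 5, and rejoins the route at 10.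

**Step 5.** The most likely failure is poor facial selectivity, because the CH2Bpin group is slim and the C7 aryl group shields the other face to some degree. The fallback installs a larger steering group on C9 before the addition. From 8, NaOH/H2O2 gives alcohol F2. TIPSCl and imidazole give the silyl ether F3. Hydroboration–oxidation as in step 5 gives F4, and TBAF returns to the route at 10.

**Step 3.** Three things may go wrong:
- attack at the unsubstituted allyl terminus;
- erosion of the enantiomeric purity by reversible ionisation of the electron-rich product ether;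
- acetyl transfer from 3 to 6.

The fallback separates the creation of the stereocentre from the joining of the halves. From 3, the same iridium catalyst with potassium triethylsilanolate, a small oxygen nucleophile, gives the silyl ether F5, and TBAF gives the (S)-allylic alcohol F6. Its purity can be raised by lipase-catalysed acylation of the residual R enantiomer. Compound 6 is converted with CBr4/PPh3 into the bromide F7. Williamson etherification of F6 with F7 (NaH, THF, 0 °C) forms O1–C9' instead of C7–O1 and rejoins the route at 7.

**Step 6.** The most likely failure is over-reduction, that is hydrogenolysis of C7'–OH or C7–O1 once the phenols are free and the benzylic positions are more activated. The fallback masks the alcohols during the hydrogenolysis. From 10, TESCl and imidazole give the bis(silyl ether) F8. H2 over Pd/C in EtOAc gives the diphenol F9, and TBAF buffered with AcOH gives 11.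

## Further compounds

F1 | step 4 | titanabicycle, Ti(OiPr)2 bound to C9 and C7' | CC(C)O[Ti]1(OC(C)C)C[C@@H]2[C@@H](c3ccc(OCc4ccccc4)c(OC)c3)OCC2=C1c1ccc(OCc2ccccc2)c(OC)c1
F2 | step 4 | 2,3-trans-(4Z)-2-aryl-4-benzylidene-3-(hydroxymethyl)oxolane | COc1cc(/C=C2\CO[C@H](c3ccc(OCc4ccccc4)c(OC)c3)[C@H]2CO)ccc1OCc1ccccc1
F3 | step 5 | triisopropylsilyl ether of F2 | COc1cc(/C=C2\CO[C@H](c3ccc(OCc4ccccc4)c(OC)c3)[C@H]2CO[Si](C(C)C)(C(C)C)C(C)C)ccc1OCc1ccccc1
F4 | step 5 | 9-O-triisopropylsilyl-di-O-benzyl derivative of the target | COc1cc([C@@H](O)[C@H]2CO[C@H](c3ccc(OCc4ccccc4)c(OC)c3)[C@H]2CO[Si](C(C)C)(C(C)C)C(C)C)ccc1OCc1ccccc1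
F5 | step 3 | (S)-1-arylallyl triethylsilyl ether | CC[Si](CC)(CC)O[C@H](c1ccc(OCc2ccccc2)c(OC)c1)C=C
F6 | step 3 | (1S)-1-[4-(benzyloxy)-3-methoxyphenyl]prop-2-en-1-ol | O[C@H](c1ccc(OCc2ccccc2)c(OC)c1)C=C
F7 | step 3 | 1-(benzyloxy)-4-(3-bromoprop-1-yn-1-yl)-2-methoxybenzene | COc1cc(C#CCBr)ccc1OCc1ccccc1
F8 | step 6 | 7',9-bis-O-triethylsilyl-di-O-benzyl derivative of the target | COc1cc([C@@H](O[Si](CC)(CC)CC)[C@H]2CO[C@H](c3ccc(OCc4ccccc4)c(OC)c3)[C@H]2CO[Si](CC)(CC)CC)ccc1OCc1ccccc1
F9 | step 6 | 7',9-bis-O-triethylsilyl derivative of the target | COc1cc([C@@H](O[Si](CC)(CC)CC)[C@H]2CO[C@H](c3ccc(O)c(OC)c3)[C@H]2CO[Si](CC)(CC)CC)ccc1O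
A1 | alternative 1 | (4R)-4-{(S)-aryl[(tert-butyldimethylsilyl)oxy]methyl}oxolan-2-one | COc1cc([C@@H](O[Si](C)(C)C(C)(C)C)[C@H]2COC(=O)C2)ccc1OCc1ccccc1
A2 | alternative 1 | trans-α-[aryl(hydroxy)methyl] aldol adduct of A1 (C7 epimers) | COc1cc([C@@H](O[Si](C)(C)C(C)(C)C)[C@H]2COC(=O)[C@@H]2C(O)c2ccc(OCc3ccccc3)c(OC)c2)ccc1OCc1ccccc1
A3 | alternative 2 | dimethyl 2,3-bis[4-(benzyloxy)-3-methoxybenzoyl]butanedioate (stereolabile) | COC(=O)C(C(=O)c1ccc(OCc2ccccc2)c(OC)c1)C(C(=O)OC)C(=O)c1ccc(OCc2ccccc2)c(OC)c1
A4 | alternative 2 | exo,exo-2,6-diaryl-3,7-dioxabicyclo[3.3.0]octane-4,8-dione (C2-symmetric) | COc1cc([C@H]2OC(=O)[C@@H]3[C@@H](c4ccc(OCc5ccccc5)c(OC)c4)OC(=O)[C@H]23)ccc1OCc1ccccc1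
A5 | alternative 3 | (2S)-2-[4-(benzyloxy)-3-methoxyphenyl]-2,5-dihydrofuran | COc1cc([C@H]2OCC=C2)ccc1OCc1ccccc1
A6 | alternative 3 | 2,7-diaryl-3-oxabicyclo[3.2.0]heptan-6-one (both aryl groups exo) | COc1cc([C@H]2C(=O)[C@@H]3[C@@H](c4ccc(OCc5ccccc5)c(OC)c4)OC[C@H]23)ccc1OCc1ccccc1
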